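Assumption: the target has no stereocentre (it is achiral), so there is no enantiomer to select; the tether is read as fourteen CH2 groups (C30H42O8).

**Retrosynthetic overview**
1. C–O: the two OH groups are removed to give a bis(methoxyquinone) with one ring C–H per ring; forward, nucleophilic epoxidation and acid isomerisation put OH on exactly that carbon.
2. C=O: the bis(methoxyquinone) goes back to a bis(1,3-dimethoxyarene). The rings differ only in what sits between the two OMe groups (methyl in ring A, the chain in ring B), and this fixes which OMe survives.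
3. Key C–C disconnection: both ArCH2–CH2 bonds. Each benzaldehyde carbon is used with reversed polarity (N–H hydrazone as benzyl-anion equivalent, N2 lost) against one end of a C12 α,ω-dibromide, so two acceptor carbons are joined (1 + 12 + 1 = 14 chain carbons).
4. Ring order: no carbocycle is built. Ring A is attached first, ring B second, and both are oxidised together; the only rings formed are two transient oxiranes (step 4), opened in step 5.

**Route**

Step 1
Reactants: 1 3,5-dimethoxy-4-methylbenzaldehyde; 2 1,12-dibromododecane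
Product: 4 5-(13-bromotridecyl)-1,3-dimethoxy-2-methylbenzene, via hydrazone 3 (not isolated)
Conditions: N2H4·H2O (1.1 equiv), THF, rt; then 2 (4 equiv), Ni(cod)2 (10 mol %), PMe3 (20 mol %), K3PO4 (2 equiv), THF, 50 °C
Reagents that add atoms: none
Why: Carbonyl umpolung: hydrazone 3, deprotonated at N–H, delivers its former aldehyde carbon as a benzyl-anion (d1) nucleophile to the primary C–Br bond on zerovalent nickel and then expels N2 (nickel-catalysed denitrogenative hydrazone–alkyl halide cross-coupling, Wolff–Kishner type), so two electrophilic carbons are joined with no functional group left behind, while the fourfold excess of 2 keeps the second C–Br bond intact; no stereocentre is formed.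

Step 2
Reactants: 5 2,6-dimethoxy-4-methylbenzaldehyde; 4 5-(13-bromotridecyl)-1,3-dimethoxy-2-methylbenzene
Product: 7 2-[14-(3,5-dimethoxy-4-methylphenyl)tetradecyl]-1,3-dimethoxy-5-methylbenzene, via hydrazone 6 (not isolated)
Conditions: 5 (1.5 equiv), N2H4·H2O, THF, rt; then 4, Ni(cod)2 (10 mol %), PMe3 (20 mol %), K3PO4 (2 equiv), THF, 60 °C
Reagents that add atoms: none
Why: The same hydrazone umpolung cross-coupling, now with the di-ortho-methoxy hydrazone 6 in excess over primary bromide 4, places the chain on the ring carbon between the two methoxy groups of ring B and completes the 14-carbon tether; no stereocentre is formed.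

Step 3
Reactants: 7 2-[14-(3,5-dimethoxy-4-methylphenyl)tetradecyl]-1,3-dimethoxy-5-methylbenzene
Product: 8 3-methoxy-2-[14-(5-methoxy-4-methyl-3,6-dioxocyclohexa-1,4-dien-1-yl)tetradecyl]-5-methylcyclohexa-2,5-diene-1,4-dione
Conditions: 30% aq. H2O2, HCO2H, CH2Cl2, 25 °C
Reagents that add atoms: hydrogen peroxide, OO; water, O
Why: Performic acid hydroxylates the ring C–H that is ortho and para to the two OMe groups and oxidises the resulting p-methoxyphenol on to the quinone with loss of methanol (oxidative demethylation of a methoxyarene to a methoxy-p-benzoquinone, the reaction type used to make the coenzyme Q ring from a trimethoxytoluene); the two C–H of each ring are equivalent, so each ring can give only one quinone, with the surviving OMe next to methyl in ring A and next to the chain in ring B.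

Step 4
Reactants: 8 3-methoxy-2-[14-(5-methoxy-4-methyl-3,6-dioxocyclohexa-1,4-dien-1-yl)tetradecyl]-5-methylcyclohexa-2,5-diene-1,4-dione
Product: 9 1-[14-(4-methoxy-6-methyl-2,5-dioxo-7-oxabicyclo[4.1.0]hept-3-en-3-yl)tetradecyl]-3-methoxy-4-methyl-7-oxabicyclo[4.1.0]hept-3-ene-2,5-dione
Conditions: t-BuOOH (decane), DBU (0.3 equiv), CH2Cl2, 0 °C
Reagents that add atoms: tert-butyl hydroperoxide, CC(C)(C)OO
Why: Weitz–Scheffer nucleophilic epoxidation: t-BuOO− adds to the only unsubstituted ring carbon of each quinone, which is the β-carbon of the carbonyl not deactivated by vinylogous-ester conjugation with OMe, and the enolate closes the cis-oxirane, while the methoxy-bearing double bond is too electron-rich to react; the four new stereocentres (racemic, two diastereomers) are erased in step 5.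

Step 5
Reactants: 9 1-[14-(4-methoxy-6-methyl-2,5-dioxo-7-oxabicyclo[4.1.0]hept-3-en-3-yl)tetradecyl]-3-methoxy-4-methyl-7-oxabicyclo[4.1.0]hept-3-ene-2,5-dione
Product: 10 2-hydroxy-3-[14-(5-hydroxy-2-methoxy-4-methyl-3,6-dioxocyclohexa-1,4-dien-1-yl)tetradecyl]-5-methoxy-6-methylcyclohexa-2,5-diene-1,4-dione
Conditions: conc. H2SO4, 0 °C to rt, 10 min; then ice-water
Reagents that add atoms: none
Why: Acid-promoted opening of each oxirane at its fully substituted carbon with loss of the adjacent oxirane proton (epoxy-ketone to enol isomerisation, the classical quinone oxide to hydroxyquinone conversion) leaves the oxygen on the former C–H carbon, so OH ends next to the chain in ring A and next to the methyl group in ring B, and no stereocentre remains.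

**Compound list**
1 | 3,5-dimethoxy-4-methylbenzaldehyde | COc1cc(C=O)cc(OC)c1C | starting material
2 | 1,12-dibromododecane | BrCCCCCCCCCCCCBr | starting material
3 | (E)-(3,5-dimethoxy-4-methylbenzylidene)hydrazine (N–H hydrazone of 1) | COc1cc(/C=N/N)cc(OC)c1C | intermediate (not isolated)
4 | 5-(13-bromotridecyl)-1,3-dimethoxy-2-methylbenzene | COc1cc(CCCCCCCCCCCCCBr)cc(OC)c1C | intermediate
5 | 2,6-dimethoxy-4-methylbenzaldehyde | COc1cc(C)cc(OC)c1C=O | starting material
6 | (E)-(2,6-dimethoxy-4-methylbenzylidene)hydrazine (N–H hydrazone of 5) | COc1cc(C)cc(OC)c1/C=N/N | intermediate (not isolated)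
7 | 2-[14-(3,5-dimethoxy-4-methylphenyl)tetradecyl]-1,3-dimethoxy-5-methylbenzene (ring B carries the chain between its two OMe groups; ring A carries it para to methyl) | COc1cc(C)cc(OC)c1CCCCCCCCCCCCCCc1cc(OC)c(C)c(OC)c1 | intermediate
8 | 3-methoxy-2-[14-(5-methoxy-4-methyl-3,6-dioxocyclohexa-1,4-dien-1-yl)tetradecyl]-5-methylcyclohexa-2,5-diene-1,4-dione (bis(methoxy-p-benzoquinone), one ring C–H per ring) | COC1=C(C)C(=O)C=C(CCCCCCCCCCCCCCC2=C(OC)C(=O)C(C)=CC2=O)C1=O | intermediate
9 | 1-[14-(4-methoxy-6-methyl-2,5-dioxo-7-oxabicyclo[4.1.0]hept-3-en-3-yl)tetradecyl]-3-methoxy-4-methyl-7-oxabicyclo[4.1.0]hept-3-ene-2,5-dione (bis-oxide of 8 at the two C(H)=C(alkyl) bonds; each oxirane cis-fused, racemic, mixture of two diastereomers, stereocentres not defined) | COC1=C(C)C(=O)C2OC2(CCCCCCCCCCCCCCC3=C(OC)C(=O)C4(C)OC4C3=O)C1=O | intermediate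
10 | 2-hydroxy-3-[14-(5-hydroxy-2-methoxy-4-methyl-3,6-dioxocyclohexa-1,4-dien-1-yl)tetradecyl]-5-methoxy-6-methylcyclohexa-2,5-diene-1,4-dione (achiral) | COC1=C(C)C(=O)C(O)=C(CCCCCCCCCCCCCCC2=C(OC)C(=O)C(C)=C(O)C2=O)C1=O | target

**Totals**
Total steps: 5. Longest linear sequence: 5 (1 → 4 → 7 → 8 → 9 → 10; aldehyde 5 enters directly in step 2).

**Steps most likely to fail and fallbacks**

Step 2. The hydrazone carbon of 6 is flanked by two ortho-methoxy groups, so C–C coupling may lose to N-alkylation or azine formation; the same chemistry with the unhindered partner in step 1 is less exposed. The fallback sets out from 5 and comes back at 7. Aldehyde 5 is condensed with propane-1,3-dithiol (BF3·OEt2, CH2Cl2) to 2-(2,6-dimethoxy-4-methylphenyl)-1,3-dithiane F1. n-BuLi (THF, −30 °C) turns this into 2-lithio-2-(2,6-dimethoxy-4-methylphenyl)-1,3-dithiane F2, a stoichiometric acyl-anion equivalent. F2 is alkylated by bromide 4 to 2-(2,6-dimethoxy-4-methylphenyl)-2-[13-(3,5-dimethoxy-4-methylphenyl)tridecyl]-1,3-dithiane F3, and Raney Ni in refluxing EtOH strips the sulfur to give 7.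

Step 3. Both rings must undergo hydroxylation and oxidative demethylation without a third activating OMe, so incomplete conversion or over-oxidation is possible. The fallback sets out from 7 and comes back at 8. NaSEt in DMF at 140 °C removes exactly one methyl group per ring (the phenoxide formed shields the second ether) to give 2-[14-(3-hydroxy-5-methoxy-4-methylphenyl)tetradecyl]-3-methoxy-5-methylphenol F4. ON(SO3K)2 in KH2PO4-buffered aqueous acetone (Teuber oxidation) then oxidises each phenol at its free para position to 8.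

Step 4. The bis(methoxyquinone) is base-sensitive, and the bis-oxide must then survive strong acid in step 5 without losing OMe. The fallback sets out from 8 and comes back at 10, replacing steps 4 and 5. Thiele–Winter acetoxylation (Ac2O, BF3·OEt2, 40 °C) adds acetate at the single free ring carbon of each quinone and gives 3-[14-(2,3,5-triacetoxy-6-methoxy-4-methylphenyl)tetradecyl]-5-methoxy-6-methylbenzene-1,2,4-triyl triacetate F5. HCl in degassed MeOH removes the six acetyl groups to 3-[14-(2,3,5-trihydroxy-6-methoxy-4-methylphenyl)tetradecyl]-5-methoxy-6-methylbenzene-1,2,4-triol F6, and letting air into the solution oxidises both triol rings to 10.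

**Further compounds**
F1 | step 2 | 2-(2,6-dimethoxy-4-methylphenyl)-1,3-dithiane | COc1cc(C)cc(OC)c1C1SCCCS1
F2 | step 2 | 2-lithio-2-(2,6-dimethoxy-4-methylphenyl)-1,3-dithiane | [Li]C1(SCCCS1)c1c(OC)cc(C)cc1OC
F3 | step 2 | 2-(2,6-dimethoxy-4-methylphenyl)-2-[13-(3,5-dimethoxy-4-methylphenyl)tridecyl]-1,3-dithiane | COc1cc(C)cc(OC)c1C1(CCCCCCCCCCCCCc2cc(OC)c(C)c(OC)c2)SCCCS1
F4 | step 3 | 2-[14-(3-hydroxy-5-methoxy-4-methylphenyl)tetradecyl]-3-methoxy-5-methylphenol | COc1cc(C)cc(O)c1CCCCCCCCCCCCCCc1cc(O)c(C)c(OC)c1
F5 | step 4 | 3-[14-(2,3,5-triacetoxy-6-methoxy-4-methylphenyl)tetradecyl]-5-methoxy-6-methylbenzene-1,2,4-triyl triacetate | COc1c(C)c(OC(C)=O)c(OC(C)=O)c(CCCCCCCCCCCCCCc2c(OC)c(OC(C)=O)c(C)c(OC(C)=O)c2OC(C)=O)c1OC(C)=O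
F6 | step 4 | 3-[14-(2,3,5-trihydroxy-6-methoxy-4-methylphenyl)tetradecyl]-5-methoxy-6-methylbenzene-1,2,4-triol | COc1c(C)c(O)c(O)c(CCCCCCCCCCCCCCc2c(OC)c(O)c(C)c(O)c2O)c1O
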